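**Retrosynthetic overview**

1. Target 18 ⇐ hydride addition to one C1 of the bis(quinone methide) 17 ⇐ dehydration of bis-lactol 16 ⇐ DIBAL-H reduction of the C2-symmetric bis-lactone 15.
2. 15 ⇐ open-chain methylene-bridged bis(diketo-dioxinone) 12, which holds no carbocycle. Base closes both carbocycles first (C8a–C4a), then acid closes both lactone rings (O2–C1).
3. Feature the strategy rests on: each carbocycle C4a–C5–C6–C7–C8–C8a is a C5-methylated pentaketide resorcylate and the CH2 bridge joins C7 to C7′. In the open chain C7 is the one CH2 lying between two carbonyl-level carbons (C6 and C8), so the bridge can be set between two chains before any ring exists.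
4. 12 ⇐ oxidation of bis-aldol 11 ⇐ Knoevenagel–Michael union of two chains 8 with formaldehyde at C7, done while C4a is still a carbinol ⇐ dianion of keto-dioxinone 7 + aldehyde 4.
5. 4 ⇐ methyl (R)-3-hydroxybutanoate 1 by Fráter–Seebach methylation (sets C4 relative to C3); 7 ⇐ trimethyldioxinone 5 + propionyl chloride 6.

Key step: step 8

Remark: C5, C7 and the C4a carbinol are mixtures (also keto–enol) in 8, 10, 11 and 12 and are drawn without configuration because all become sp2 carbons; 17 and 18 are drawn as the 8-oxo-6-hydroxy tautomer, which equilibrates with the 6-oxo-8-hydroxy form by proton transfer.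

Numbering used throughout (isochroman): pyran C1, O2, C3, C4; carbocycle C4a, C5, C6, C7, C8, C8a.

**Route**

Step 1
Reactants: 1 methyl (R)-3-hydroxybutanoate
Product: 2 methyl (2R,3R)-3-hydroxy-2-methylbutanoate
Conditions: LDA (2.2 equiv), THF, −78 → −20 °C; MeI, DMPU, −78 → 0 °C
Reagents that add atoms: iodomethane, CI
Why: Fráter–Seebach alkylation; the chelated lithium alkoxide–enolate is methylated on the face away from the C3 methyl group, which should give the anti (2R,3R) ester and so sets C4 relative to C3.

Step 2
Reactants: 2 methyl (2R,3R)-3-hydroxy-2-methylbutanoate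
Product: 3 methyl (2R,3R)-2-methyl-3-[(triethylsilyl)oxy]butanoate
Conditions: TESCl, imidazole, CH2Cl2, 0 °C → rt
Reagents that add atoms: chlorotriethylsilane, CC[Si](Cl)(CC)CC
Why: Imidazole-promoted silylation of a secondary alcohol; the triethylsilyl ether is chosen because it survives enolate, amine and periodinane conditions but falls to mild acid in step 8.

Step 3
Reactants: 3 methyl (2R,3R)-2-methyl-3-[(triethylsilyl)oxy]butanoate
Product: 4 (2R,3R)-2-methyl-3-[(triethylsilyl)oxy]butanal
Conditions: DIBAL-H (1.1 equiv), CH2Cl2, −78 °C; MeOH, Rochelle salt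
Reagents that add atoms: none
Why: Partial DIBAL-H reduction of an ester; the tetrahedral aluminate persists at −78 °C and the non-basic conditions leave the α-stereocentre untouched (the aldehyde is used at once).

Step 4
Reactants: 5 2,2,6-trimethyl-4H-1,3-dioxin-4-one, 6 propionyl chloride
Product: 7 2,2-dimethyl-6-(2-oxobutyl)-4H-1,3-dioxin-4-one
Conditions: LiHMDS (2 equiv), 5 (2 equiv), THF, −78 °C; then 6 (1 equiv), −78 °C
Reagents that add atoms: none
Why: Vinylogous Claisen acylation; the 6-methyl group of the dioxinone is deprotonated and acylated at that carbon by the acid chloride, the second equivalent of dienolate taking up the acidic proton of the product.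

Step 5
Reactants: 7 2,2-dimethyl-6-(2-oxobutyl)-4H-1,3-dioxin-4-one, 4 (2R,3R)-2-methyl-3-[(triethylsilyl)oxy]butanal
Product: 8 6-[(5S,6R)-4-hydroxy-3,5-dimethyl-2-oxo-6-[(triethylsilyl)oxy]heptyl]-2,2-dimethyl-4H-1,3-dioxin-4-one (mixture at the two new centres)
Conditions: LDA (2.1 equiv), THF, −78 → −40 °C; then 4, −78 °C; AcOH quench at −78 °C
Reagents that add atoms: none
Why: Dianion aldol addition (Weiler-type); after deprotonation at C7 the second deprotonation at the ethyl CH2 (C5) gives the more reactive terminus, which adds to the aldehyde to form C5–C4a, and the two new centres need no control because both become sp2 later.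

Step 6
Reactants: 8 aldol chain (2 equiv), 9 formaldehyde (1 equiv)
Product: 11 methylene-bridged bis(hydroxy-keto-dioxinone) (two units of 8 joined C7–CH2–C7′), via C7-methylidene keto-dioxinone 10 (not isolated)
Conditions: aq. CH2O (0.5 equiv per 8), piperidine (10 mol %), AcOH (10 mol %), MeCN, 0 °C → rt
Reagents that add atoms: none
Why: Knoevenagel condensation then Michael addition; in 8 C7 is the only CH2 between two carbonyl-level carbons while C5 is still a plain ketone α-methine because C4a is a carbinol, so formaldehyde should condense at C7 to give 10 and a second molecule of 8 should add through its C7, with neither a C5 Michael donor nor amine-induced aromatisation possible at this oxidation level.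

Step 7
Reactants: 11 methylene-bridged bis(hydroxy-keto-dioxinone)
Product: 12 methylene-bridged bis(diketo-dioxinone), C3 and C3′ triethylsilyl ethers
Conditions: Dess–Martin periodinane (2.6 equiv), CH2Cl2, 0 °C → rt; cold Na2S2O3/NaHCO3 wash; used crude
Reagents that add atoms: none
Why: Dess–Martin oxidation of both β-hydroxy ketones to β-diketones under non-basic conditions, which leaves the silyl ethers and the dioxinones intact and should deliver the precursor without starting its cyclisation (no chromatography).

Step 8
Reactants: 12 methylene-bridged bis(diketo-dioxinone)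
Product: 15 7,7′-methylenebis[(3R,4S)-6,8-dihydroxy-3,4,5-trimethylisochroman-1-one], via bis(benzodioxinone) bis(triethylsilyl ether) 13 (not isolated), via bis(benzodioxinone) diol 14 (not isolated)
Conditions: Et3N (10 equiv), CH2Cl2, rt → 40 °C; then TFA–H2O (excess over Et3N) added to the same flask, rt → 40 °C
Reagents that add atoms: none
Why: Triethylamine removes the C7–H of each half (flanked by the C6 ketone and the dioxinone) to give a dienolate whose carbon C8a adds to the C4a ketone (6-enolexo-exo-trig aldol, bond C8a–C4a), and loss of water followed by enolisation of C6 through the single C5–H should give each benzodioxinone irreversibly. The closest known reaction is the amine-mediated cycloaromatisation of diketo-dioxinones to isopropylidene-protected resorcylates followed by lactonisation through a side-chain alcohol, here run twice in one molecule on a chain substituted at C5 and C7 and with an α-branched C4a ketone. Acid then cleaves both silyl ethers and each C3 hydroxyl attacks the C1 acyl carbon (6-exo-trig) with expulsion of acetone, which closes the lactone and frees the C8 phenol. No stereocentre is created: the labile C5 and C7 centres become aromatic carbons, and C3 and C4 are carried through because the C4a/C6 diketone enolises toward C5 and triethylamine is too weak to remove the C4–H. The step needs C-cyclisation over O-cyclisation by the C3 oxygen (hemiketal or dihydropyranone formation), which is secured by keeping that oxygen silylated until both carbocycles are aromatic, and it needs to outrun reversible cross-half aldol and retro-Michael events, for which aromatisation is the only irreversible exit.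

Step 9
Reactants: 15 7,7′-methylenebis[(3R,4S)-6,8-dihydroxy-3,4,5-trimethylisochroman-1-one]
Product: 16 7,7′-methylenebis[(3R,4S)-3,4,5-trimethylisochromane-1,6,8-triol] (bis-lactol, anomeric mixture)
Conditions: DIBAL-H (8 equiv), THF–CH2Cl2, −78 °C; Rochelle salt
Reagents that add atoms: none
Why: DIBAL-H reduction of δ-lactones to lactols; four equivalents are consumed by the phenols and the tetrahedral aluminates should persist at −78 °C until work-up.

Step 10
Reactants: 16 bis-lactol
Product: 17 7,7′-methylenebis[(3R,4S)-6-hydroxy-3,4,5-trimethyl-3,4-dihydro-8H-isochromen-8-one] (bis(quinone methide))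
Conditions: p-TsOH·H2O (5 mol %), 4 Å MS, CH2Cl2, rt
Reagents that add atoms: none
Why: Acid-catalysed dehydration of a lactol; ionisation at C1 is assisted by the ortho (C8) and para (C6) hydroxyls and loss of a phenolic proton gives the citrinin-type quinone methide, the sieves pulling the hydrate equilibrium to the dehydrated side.

Step 11
Reactants: 17 bis(quinone methide)
Product: 18 Dicitrinone I
Conditions: NaBH4 (0.3 equiv, in portions), THF–MeOH, −40 °C; aq. NH4Cl
Reagents that add atoms: none
Why: Conjugate hydride addition to C1 of a quinone methide, which restores the aromatic ring (the reaction type by which citrinin is reduced to dihydrocitrinin); with one hydride equivalent the two identical halves react statistically, so 18 should be separated from recovered 17 (resubmitted) and from over-reduced material.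

**Compound list**

1 | methyl (R)-3-hydroxybutanoate | C[C@@H](O)CC(=O)OC | starting material
2 | methyl (2R,3R)-3-hydroxy-2-methylbutanoate | COC(=O)[C@H](C)[C@@H](C)O | intermediate
3 | methyl (2R,3R)-2-methyl-3-[(triethylsilyl)oxy]butanoate | COC(=O)[C@H](C)[C@@H](C)O[Si](CC)(CC)CC | intermediate
4 | (2R,3R)-2-methyl-3-[(triethylsilyl)oxy]butanal | O=C[C@H](C)[C@@H](C)O[Si](CC)(CC)CC | intermediate
5 | 2,2,6-trimethyl-4H-1,3-dioxin-4-one | CC1=CC(=O)OC(C)(C)O1 | starting material
6 | propionyl chloride | CCC(=O)Cl | starting material
7 | 2,2-dimethyl-6-(2-oxobutyl)-4H-1,3-dioxin-4-one | CCC(=O)CC1=CC(=O)OC(C)(C)O1 | intermediate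
8 | 6-[(5S,6R)-4-hydroxy-3,5-dimethyl-2-oxo-6-[(triethylsilyl)oxy]heptyl]-2,2-dimethyl-4H-1,3-dioxin-4-one | CC1(C)OC(=O)C=C(CC(=O)C(C)C(O)[C@H](C)[C@@H](C)O[Si](CC)(CC)CC)O1 | intermediate
9 | formaldehyde | C=O | starting material
10 | C7-methylidene derivative of 8 (not isolated) | C=C(C(=O)C(C)C(O)[C@H](C)[C@@H](C)O[Si](CC)(CC)CC)C1=CC(=O)OC(C)(C)O1 | intermediate
11 | methylene-bridged bis(hydroxy-keto-dioxinone), C7–CH2–C7′ | C(C(C(=O)C(C)C(O)[C@H](C)[C@@H](C)O[Si](CC)(CC)CC)C1=CC(=O)OC(C)(C)O1)C(C(=O)C(C)C(O)[C@H](C)[C@@H](C)O[Si](CC)(CC)CC)C1=CC(=O)OC(C)(C)O1 | intermediate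
12 | methylene-bridged bis(diketo-dioxinone), C3/C3′ triethylsilyl ethers | C(C(C(=O)C(C)C(=O)[C@H](C)[C@@H](C)O[Si](CC)(CC)CC)C1=CC(=O)OC(C)(C)O1)C(C(=O)C(C)C(=O)[C@H](C)[C@@H](C)O[Si](CC)(CC)CC)C1=CC(=O)OC(C)(C)O1 | intermediate
13 | 8,8′-methylenebis{7-hydroxy-2,2,6-trimethyl-5-[(2S,3R)-3-[(triethylsilyl)oxy]butan-2-yl]-4H-1,3-benzodioxin-4-one} (not isolated) | C(c1c(O)c(C)c([C@H](C)[C@@H](C)O[Si](CC)(CC)CC)c2c1OC(C)(C)OC2=O)c1c(O)c(C)c([C@H](C)[C@@H](C)O[Si](CC)(CC)CC)c2c1OC(C)(C)OC2=O | intermediate
14 | 8,8′-methylenebis{7-hydroxy-5-[(2S,3R)-3-hydroxybutan-2-yl]-2,2,6-trimethyl-4H-1,3-benzodioxin-4-one} (not isolated) | C(c1c(O)c(C)c([C@H](C)[C@@H](C)O)c2c1OC(C)(C)OC2=O)c1c(O)c(C)c([C@H](C)[C@@H](C)O)c2c1OC(C)(C)OC2=O | intermediate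
15 | 7,7′-methylenebis[(3R,4S)-6,8-dihydroxy-3,4,5-trimethylisochroman-1-one] | C(c1c(O)c(C)c2c(c1O)C(=O)O[C@H](C)[C@H]2C)c1c(O)c(C)c2c(c1O)C(=O)O[C@H](C)[C@H]2C | intermediate
16 | 7,7′-methylenebis[(3R,4S)-3,4,5-trimethylisochromane-1,6,8-triol] | C(c1c(O)c(C)c2c(c1O)C(O)O[C@H](C)[C@H]2C)c1c(O)c(C)c2c(c1O)C(O)O[C@H](C)[C@H]2C | intermediate
17 | 7,7′-methylenebis[(3R,4S)-6-hydroxy-3,4,5-trimethyl-3,4-dihydro-8H-isochromen-8-one] | C(C1=C(O)C(C)=C2C(=CO[C@H](C)[C@H]2C)C1=O)C1=C(O)C(C)=C2C(=CO[C@H](C)[C@H]2C)C1=O | intermediate
18 | Dicitrinone I | CC1=C2C(=CO[C@H](C)[C@H]2C)C(=O)C(Cc2c(O)c(C)c3c(c2O)CO[C@H](C)[C@H]3C)=C1O | target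

**Step count**

Total steps: 11. Longest linear sequence: 10 (steps 1–3 and 5–11; step 4 is the side branch).

**Three steps most likely to fail**

1. Step 8. Addition of C8a to the doubly α-branched C4a ketone may be slow, so that retro-Michael loss of the bridge or reversible cross-half aldol closure consumes the material, or only one half aromatises; forcing conditions could also erode C4. The fallback moves the bridge behind ring formation and uses known chemistry only. It sets out from 8: Dess–Martin oxidation should give the monomeric diketo-dioxinone F1; triethylamine should aromatise it to the monomeric benzodioxinone silyl ether F2; acid should remove the silyl group to the benzodioxinone alcohol F3, which lactonises with loss of acetone to (3R,4S)-6,8-dihydroxy-3,4,5-trimethylisochroman-1-one F4. Two molecules of F4 are then joined with aqueous formaldehyde under acid catalysis by electrophilic substitution at C7, the only free ring position and ortho to both hydroxyls, which comes back to the route at 15.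

2. Step 6. The C4a hydroxyl may capture the C7-methylidene by 6-endo oxa-Michael addition, the β-hydroxy ketone may undergo retro-aldol cleavage under amine catalysis, or a second formaldehyde may be taken up. The fallback reverses the order of bridging and aldol addition. It sets out from 7: the same Knoevenagel–Michael reaction with formaldehyde, now on a substrate with no hydroxyl, should give the methylene-bridged bis(keto-dioxinone) F5. Deprotonation of F5 with LDA (4.4 equiv) to the bis-dianion and addition of two equivalents of aldehyde 4 comes back to the route at 11.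

3. Step 9. Donation from the aluminium phenoxides may deactivate the lactone carbonyls so that reduction stalls, or the lactol aluminate may open to the chelated salicylaldehyde and be reduced further. The fallback reduces fully and then re-oxidises. It sets out from 15: LiAlH4 should give the bis(benzylic alcohol) hexaol F6; catalytic acid should ionise each 2,4-dihydroxybenzylic alcohol, which is captured by the C3 hydroxyl to give the bis(isochroman) F7; DDQ (2 equiv) should then dehydrogenate both phenolic benzylic ether positions, which comes back to the route at 17.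

**Further compounds**

F1 | step 8 | 6-[(5R,6R)-3,5-dimethyl-2,4-dioxo-6-[(triethylsilyl)oxy]heptyl]-2,2-dimethyl-4H-1,3-dioxin-4-one | CC1(C)OC(=O)C=C(CC(=O)C(C)C(=O)[C@H](C)[C@@H](C)O[Si](CC)(CC)CC)O1
F2 | step 8 | 7-hydroxy-2,2,6-trimethyl-5-[(2S,3R)-3-[(triethylsilyl)oxy]butan-2-yl]-4H-1,3-benzodioxin-4-one | Cc1c(O)cc2OC(C)(C)OC(=O)c2c1[C@H](C)[C@@H](C)O[Si](CC)(CC)CC
F3 | step 8 | 7-hydroxy-5-[(2S,3R)-3-hydroxybutan-2-yl]-2,2,6-trimethyl-4H-1,3-benzodioxin-4-one | Cc1c(O)cc2OC(C)(C)OC(=O)c2c1[C@H](C)[C@@H](C)O
F4 | step 8 | (3R,4S)-6,8-dihydroxy-3,4,5-trimethylisochroman-1-one | Cc1c(O)cc(O)c2C(=O)O[C@H](C)[C@@H](C)c12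
F5 | step 6 | 6,6′-(3,7-dioxononane-4,6-diyl)bis(2,2-dimethyl-4H-1,3-dioxin-4-one) | CCC(=O)C(CC(C(=O)CC)C1=CC(=O)OC(C)(C)O1)C1=CC(=O)OC(C)(C)O1
F6 | step 9 | 2,2′-methylenebis{4-(hydroxymethyl)-5-[(2S,3R)-3-hydroxybutan-2-yl]-6-methylbenzene-1,3-diol} | C(c1c(O)c(C)c([C@H](C)[C@@H](C)O)c(CO)c1O)c1c(O)c(C)c([C@H](C)[C@@H](C)O)c(CO)c1O
F7 | step 9 | 7,7′-methylenebis[(3R,4S)-3,4,5-trimethylisochromane-6,8-diol] | C(c1c(O)c(C)c2c(c1O)CO[C@H](C)[C@H]2C)c1c(O)c(C)c2c(c1O)CO[C@H](C)[C@H]2C
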